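**Plan**
- Retrosynthesis: first the six benzyl ethers and the C4–H bond of the upper flavan (from a C4 carbinol) are cut. Then, in one operation, the aryl ether bond O1–C8a of the lower (epiafzelechin) unit and the interflavan bond C4(upper)–C8(lower). Then C2–aryl (Grignard/aldehyde) and C3–C4 (glycolate alkylation) of the lower chain, and C2–aryl of the upper flavanone (conjugate addition to a chromone).
- Enabling feature: in ring A of the lower unit the ether carbon C8a and the interflavan carbon C8 are neighbours; C8 is flanked by the C7 oxygen and C8a by the C4a–C4–C3–C2–O chain. An aryne across C8–C8a, released from a C8 iodide and a C8a arenesulfonate (both lost in the event), takes up the C2 alkoxide at C8a and, through the resulting C8 carbanion, the C4 ketone of the upper flavanone.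
- Forward order: ring A aldehyde → iodide and sulfonate → benzylic bromide → open C4–C3–C2 chain carrying ring B. The upper flavanone is made separately. The key step closes ring C of the lower unit and joins the halves; C4 reduction and debenzylation finish.
- Stereochemistry: lower C3 from the Evans glycolate alkylation; lower C2 from chelation-controlled Grignard addition, kept because the key step makes the bond at the aryl carbon and not at C2. Upper C2 comes from ligand-controlled conjugate addition; upper C4 from hydride delivery to the C4 cation under control of C2 (2,4-cis).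

Key step: step 11

Assumption: 1 and 6 are taken as catalogue building blocks (each otherwise one routine step from 2,4,6-trihydroxybenzaldehyde or from (S)-4-benzyloxazolidin-2-one), and the (R)-ligand of step 10 is assigned to the (2S) series by analogy with cyclic enones (the other ligand enantiomer is used if a trial shows the opposite sense).

**Step 1**
Reactants: 1 2,4-bis(benzyloxy)-6-hydroxybenzaldehyde
Product: 2 4,6-bis(benzyloxy)-2-hydroxy-3-iodobenzaldehyde
Conditions: NIS (1.05 equiv), TsOH·H2O (10 mol %), MeCN, 0 °C → rt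
Reagents that add atoms: N-iodosuccinimide, O=C1CCC(=O)N1I
Why: Electrophilic aromatic iodination of the chelated phenol should enter ortho to the free hydroxyl, at the open position flanked by OH and one benzyloxy group and not at the more hindered one between two benzyloxy groups, as is usual for 2-hydroxy-4,6-dialkoxyaryl carbonyl compounds.

**Step 2**
Reactants: 2 4,6-bis(benzyloxy)-2-hydroxy-3-iodobenzaldehyde
Product: 3 3,5-bis(benzyloxy)-2-formyl-6-iodophenyl 4-chlorobenzenesulfonate
Conditions: 4-ClC6H4SO2Cl (1.3 equiv), K2CO3, acetone, 50 °C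
Reagents that add atoms: 4-chlorobenzenesulfonyl chloride, O=S(=O)(Cl)c1ccc(Cl)cc1
Why: O-Sulfonylation of the phenoxide installs the arenesulfonate, the leaving group that later allows controlled aryne release from the ortho-magnesiated arene.

**Step 3**
Reactants: 3 3,5-bis(benzyloxy)-2-formyl-6-iodophenyl 4-chlorobenzenesulfonate
Product: 4 3,5-bis(benzyloxy)-2-(hydroxymethyl)-6-iodophenyl 4-chlorobenzenesulfonate
Conditions: NaBH4, THF/MeOH, 0 °C
Reagents that add atoms: none
Why: Chemoselective borohydride reduction of the aldehyde; the aryl sulfonate and aryl iodide are inert to NaBH4 at 0 °C.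

**Step 4**
Reactants: 4 3,5-bis(benzyloxy)-2-(hydroxymethyl)-6-iodophenyl 4-chlorobenzenesulfonate
Product: 5 3,5-bis(benzyloxy)-2-(bromomethyl)-6-iodophenyl 4-chlorobenzenesulfonate
Conditions: CBr4, PPh3, CH2Cl2, 0 °C; used at once
Reagents that add atoms: carbon tetrabromide, BrC(Br)(Br)Br
Why: The Appel reaction converts the benzylic alcohol into the bromide under neutral conditions that spare the sulfonate; the electron-rich benzylic bromide is not stored.

**Step 5**
Reactants: 5 3,5-bis(benzyloxy)-2-(bromomethyl)-6-iodophenyl 4-chlorobenzenesulfonate; 6 (S)-4-benzyl-3-[2-(benzyloxy)acetyl]oxazolidin-2-one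
Product: 8 3,5-bis(benzyloxy)-2-[(2R)-2-(benzyloxy)-3-[(4S)-4-benzyl-2-oxooxazolidin-3-yl]-3-oxopropyl]-6-iodophenyl 4-chlorobenzenesulfonate, via sodium enolate 7 (not isolated)
Conditions: 6 (1.3 equiv), NaN(SiMe3)2, THF, −78 °C; then 5, −78 → −45 °C
Reagents that add atoms: none
Why: Evans auxiliary alkylation: the chelated sodium Z-enolate of the glycolate imide is alkylated by the benzylic bromide on the face opposite the auxiliary benzyl group, which sets the (R) centre that becomes C3 of the lower unit, already carrying its benzyl ether.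

**Step 6**
Reactants: 8 the alkylated imide
Product: 9 3,5-bis(benzyloxy)-2-[(2R)-2-(benzyloxy)-3-hydroxypropyl]-6-iodophenyl 4-chlorobenzenesulfonate
Conditions: LiBH4, MeOH (1 equiv), THF, 0 °C
Reagents that add atoms: none
Why: Reductive cleavage of the N-acyl oxazolidinone with LiBH4 gives the primary alcohol without touching the α-stereocentre and releases the auxiliary.

**Step 7**
Reactants: 9 3,5-bis(benzyloxy)-2-[(2R)-2-(benzyloxy)-3-hydroxypropyl]-6-iodophenyl 4-chlorobenzenesulfonate
Product: 10 3,5-bis(benzyloxy)-2-[(2R)-2-(benzyloxy)-3-oxopropyl]-6-iodophenyl 4-chlorobenzenesulfonate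
Conditions: Dess–Martin periodinane, CH2Cl2, 0 °C → rt; used directly
Reagents that add atoms: none
Why: Dess–Martin oxidation gives the α-benzyloxy aldehyde under non-basic conditions that should not epimerise the α-centre.

**Step 8**
Reactants: 10 the (2R)-α-benzyloxy aldehyde; 11 4-(benzyloxy)phenylmagnesium bromide
Product: 12 3,5-bis(benzyloxy)-2-[(2R,3R)-2-(benzyloxy)-3-[4-(benzyloxy)phenyl]-3-hydroxypropyl]-6-iodophenyl 4-chlorobenzenesulfonate
Conditions: MgBr2·OEt2 (3 equiv), CH2Cl2, −78 °C; then 11 (1.3 equiv), −78 °C; aq. NH4Cl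
Reagents that add atoms: none
Why: Cram-chelate controlled Grignard addition: magnesium bridges the aldehyde oxygen and the α-benzyloxy oxygen and the aryl group adds to the less hindered face of the chelate, which should give the threo (2R,3R) alcohol, i.e. the future C2 of the lower unit with a free hydroxyl beside the benzyl-protected C3 oxygen.

**Step 9**
Reactants: 13 7-hydroxy-4H-chromen-4-one
Product: 14 7-(benzyloxy)-4H-chromen-4-one
Conditions: BnBr, K2CO3, DMF, rt
Reagents that add atoms: benzyl bromide, BrCc1ccccc1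
Why: Williamson etherification of the phenol.

**Step 10**
Reactants: 14 7-(benzyloxy)-4H-chromen-4-one; 15 4-(benzyloxy)phenylboronic acid
Product: 16 (2S)-7-(benzyloxy)-2-[4-(benzyloxy)phenyl]chroman-4-one
Conditions: 15 (2 equiv), Pd(OCOCF3)2 (5 mol %), (R)-t-BuPyOx (6 mol %), NH4PF6 (30 mol %), H2O (5 equiv), ClCH2CH2Cl, 60 °C
Reagents that add atoms: none
Why: Palladium-catalysed asymmetric conjugate addition of an arylboronic acid to a chromone (aryl transfer to C2 by migratory insertion, then protonolysis of the palladium enolate); the tert-butyl oxazoline of the ligand selects the enantioface and so should set (2S).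

**Step 11**
Reactants: 12 the (2R,3R) iodo sulfonate alcohol; 16 (2S)-7-(benzyloxy)-2-[4-(benzyloxy)phenyl]chroman-4-one
Product: 20 (2S)-7-(benzyloxy)-2-[4-(benzyloxy)phenyl]-4-[(2R,3R)-3,5,7-tris(benzyloxy)-2-[4-(benzyloxy)phenyl]chroman-8-yl]chroman-4-ol, via magnesiated sulfonate 17 (not isolated), via aryne alkoxide 18 (not isolated), via flavan-8-ylmagnesium chloride 19 (not isolated)
Conditions: iPrMgCl·LiCl (2.1 equiv), THF, −78 °C; warm to 20 °C; recool to −78 °C, LaCl3·2LiCl (1.1 equiv), 16 (1.3 equiv), −78 → 0 °C; aq. NH4Cl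
Reagents that add atoms: none
Why: Proposed new method: iodine–magnesium exchange at C8 (ortho to the sulfonate) and β-elimination of chloromagnesium 4-chlorobenzenesulfonate on warming should give the C8–C8a aryne 18, whose tethered C2 magnesium alkoxide adds to C8a to close the pyran ring and leave the C8 arylmagnesium 19, which then adds to the C4 carbonyl of 16 under LaCl3·2LiCl activation, so that the aryl ether bond and the interflavan C4–C8 bond are made in one flask. The closest known reaction types are aryne generation from 2-magnesiated aryl sulfonates with addition of magnesium amides or thiolates and electrophilic capture of the resulting aryl Grignard reagent, intramolecular alkoxide–aryne cyclisation to chromans, and the addition of 8-metalated benzylated flavan-3-ols to C4 ketones. The pyran ring closes in a 6-exo-dig mode (the attacked aryne carbon C8a lies in the new six-membered ring, C8 outside it). No bond to C2 or C3 of the lower unit is touched, so both centres (set in steps 5 and 8) are carried through with retention, and the new carbinol centre at C4 of the upper unit need not be controlled because it is planarised in step 12. The step needs oxygen at C8a, carbon at C8 and nothing at C6: the C7 benzyloxy group beside the triple bond withdraws inductively, directs the nucleophile to the distal carbon C8a and stabilises the developing carbanion at C8; the three-carbon tether can only reach C8a; and the C3 oxygen is capped as a benzyl ether so that the faster five-membered closure cannot compete.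

**Step 12**
Reactants: 20 the C4 carbinol
Product: 22 (2S,4S)-7-(benzyloxy)-2-[4-(benzyloxy)phenyl]-4-[(2R,3R)-3,5,7-tris(benzyloxy)-2-[4-(benzyloxy)phenyl]chroman-8-yl]chromane, via flavan-4-yl cation 21 (not isolated)
Conditions: Et3SiH (5 equiv), CF3CO2H (5 equiv), CH2Cl2, −40 °C
Reagents that add atoms: none
Why: Ionic hydrogenation, as used for 4-aryl-flavan-4-ols: acid ionises the tertiary, doubly benzylic carbinol to cation 21 and triethylsilane should deliver hydride axially to the half-chair whose C2 aryl group is equatorial, so that the C4 aryl group ends equatorial and cis to the C2 aryl group, giving (4S).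

**Step 13**
Reactants: 22 the hexa-O-benzyl dimer
Product: 23 (2R,3R)-8-[(2S,4S)-7-hydroxy-2-(4-hydroxyphenyl)chroman-4-yl]-2-(4-hydroxyphenyl)chromane-3,5,7-triol (CNP0254623.1)
Conditions: H2 (1 atm), Pd(OH)2/C, THF/MeOH, rt
Reagents that add atoms: none
Why: Hydrogenolysis of the six benzyl ethers; the cyclic benzylic C2–O bonds of flavans are known to survive these conditions and no stereocentre is affected.

**Compound list**
1 | 2,4-bis(benzyloxy)-6-hydroxybenzaldehyde | O=Cc1c(O)cc(OCc2ccccc2)cc1OCc1ccccc1 | starting material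
2 | 4,6-bis(benzyloxy)-2-hydroxy-3-iodobenzaldehyde | O=Cc1c(O)c(I)c(OCc2ccccc2)cc1OCc1ccccc1 | intermediate
3 | 3,5-bis(benzyloxy)-2-formyl-6-iodophenyl 4-chlorobenzenesulfonate | O=Cc1c(OS(=O)(=O)c2ccc(Cl)cc2)c(I)c(OCc2ccccc2)cc1OCc1ccccc1 | intermediate
4 | 3,5-bis(benzyloxy)-2-(hydroxymethyl)-6-iodophenyl 4-chlorobenzenesulfonate | OCc1c(OS(=O)(=O)c2ccc(Cl)cc2)c(I)c(OCc2ccccc2)cc1OCc1ccccc1 | intermediate
5 | 3,5-bis(benzyloxy)-2-(bromomethyl)-6-iodophenyl 4-chlorobenzenesulfonate | BrCc1c(OS(=O)(=O)c2ccc(Cl)cc2)c(I)c(OCc2ccccc2)cc1OCc1ccccc1 | intermediate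
6 | (S)-4-benzyl-3-[2-(benzyloxy)acetyl]oxazolidin-2-one | O=C(COCc1ccccc1)N1C(=O)OC[C@@H]1Cc1ccccc1 | starting material
7 | sodium (Z)-enolate of 6 | [Na+].[O-]/C(=C\OCc1ccccc1)N1C(=O)OC[C@@H]1Cc1ccccc1 | intermediate (not isolated)
8 | 3,5-bis(benzyloxy)-2-[(2R)-2-(benzyloxy)-3-[(4S)-4-benzyl-2-oxooxazolidin-3-yl]-3-oxopropyl]-6-iodophenyl 4-chlorobenzenesulfonate | O=C([C@H](OCc1ccccc1)Cc1c(OS(=O)(=O)c2ccc(Cl)cc2)c(I)c(OCc2ccccc2)cc1OCc1ccccc1)N1C(=O)OC[C@@H]1Cc1ccccc1 | intermediate
9 | 3,5-bis(benzyloxy)-2-[(2R)-2-(benzyloxy)-3-hydroxypropyl]-6-iodophenyl 4-chlorobenzenesulfonate | OC[C@H](OCc1ccccc1)Cc1c(OS(=O)(=O)c2ccc(Cl)cc2)c(I)c(OCc2ccccc2)cc1OCc1ccccc1 | intermediate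
10 | 3,5-bis(benzyloxy)-2-[(2R)-2-(benzyloxy)-3-oxopropyl]-6-iodophenyl 4-chlorobenzenesulfonate | O=C[C@H](OCc1ccccc1)Cc1c(OS(=O)(=O)c2ccc(Cl)cc2)c(I)c(OCc2ccccc2)cc1OCc1ccccc1 | intermediate
11 | 4-(benzyloxy)phenylmagnesium bromide (THF solution) | Br[Mg]c1ccc(OCc2ccccc2)cc1 | starting material
12 | 3,5-bis(benzyloxy)-2-[(2R,3R)-2-(benzyloxy)-3-[4-(benzyloxy)phenyl]-3-hydroxypropyl]-6-iodophenyl 4-chlorobenzenesulfonate | O[C@H](c1ccc(OCc2ccccc2)cc1)[C@H](OCc1ccccc1)Cc1c(OS(=O)(=O)c2ccc(Cl)cc2)c(I)c(OCc2ccccc2)cc1OCc1ccccc1 | intermediate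
13 | 7-hydroxy-4H-chromen-4-one | O=c1ccoc2cc(O)ccc12 | starting material
14 | 7-(benzyloxy)-4H-chromen-4-one | O=c1ccoc2cc(OCc3ccccc3)ccc12 | intermediate
15 | 4-(benzyloxy)phenylboronic acid | OB(O)c1ccc(OCc2ccccc2)cc1 | starting material
16 | (2S)-7-(benzyloxy)-2-[4-(benzyloxy)phenyl]chroman-4-one | O=C1C[C@@H](c2ccc(OCc3ccccc3)cc2)Oc2cc(OCc3ccccc3)ccc12 | intermediate
17 | chloromagnesium alkoxide of 12 magnesiated at C8 in place of iodine | Cl[Mg]O[C@H](c1ccc(OCc2ccccc2)cc1)[C@H](OCc1ccccc1)Cc1c(OS(=O)(=O)c2ccc(Cl)cc2)c([Mg]Cl)c(OCc2ccccc2)cc1OCc1ccccc1 | intermediate (not isolated)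
18 | C8–C8a aryne bearing the chloromagnesium C2 alkoxide | Cl[Mg]O[C@H](c1ccc(OCc2ccccc2)cc1)[C@H](OCc1ccccc1)CC1=C(OCc2ccccc2)C=C(OCc2ccccc2)C#C1 | intermediate (not isolated)
19 | [(2R,3R)-3,5,7-tris(benzyloxy)-2-[4-(benzyloxy)phenyl]chroman-8-yl]magnesium chloride | Cl[Mg]c1c(OCc2ccccc2)cc(OCc2ccccc2)c2c1O[C@H](c1ccc(OCc3ccccc3)cc1)[C@H](OCc1ccccc1)C2 | intermediate (not isolated)
20 | (2S)-7-(benzyloxy)-2-[4-(benzyloxy)phenyl]-4-[(2R,3R)-3,5,7-tris(benzyloxy)-2-[4-(benzyloxy)phenyl]chroman-8-yl]chroman-4-ol (C4 configuration left open) | OC1(C[C@@H](c2ccc(OCc3ccccc3)cc2)Oc2cc(OCc3ccccc3)ccc12)c1c(OCc2ccccc2)cc(OCc2ccccc2)c2c1O[C@H](c1ccc(OCc3ccccc3)cc1)[C@H](OCc1ccccc1)C2 | intermediate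
21 | C4 carbocation of 20 (trifluoroacetate) | [O-]C(=O)C(F)(F)F.[C+]1(C[C@@H](c2ccc(OCc3ccccc3)cc2)Oc2cc(OCc3ccccc3)ccc12)c1c(OCc2ccccc2)cc(OCc2ccccc2)c2c1O[C@H](c1ccc(OCc3ccccc3)cc1)[C@H](OCc1ccccc1)C2 | intermediate (not isolated)
22 | (2S,4S)-7-(benzyloxy)-2-[4-(benzyloxy)phenyl]-4-[(2R,3R)-3,5,7-tris(benzyloxy)-2-[4-(benzyloxy)phenyl]chroman-8-yl]chromane | O(Cc1ccccc1)c1ccc([C@@H]2C[C@H](c3c(OCc5ccccc5)cc(OCc5ccccc5)c4c3O[C@H](c3ccc(OCc5ccccc5)cc3)[C@H](OCc5ccccc5)C4)c3ccc(OCc5ccccc5)cc3O2)cc1 | intermediate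
23 | (2R,3R)-8-[(2S,4S)-7-hydroxy-2-(4-hydroxyphenyl)chroman-4-yl]-2-(4-hydroxyphenyl)chromane-3,5,7-triol | Oc1ccc([C@@H]2C[C@H](c3c(O)cc(O)c4c3O[C@H](c3ccc(O)cc3)[C@H](O)C4)c3ccc(O)cc3O2)cc1 | target

**Totals**
Total step count: 13. Longest linear sequence: 11 steps (steps 1–8, then 11–13).

**Steps most likely to fail**

Step 11. The aggregated magnesium alkoxide may add too slowly to the aryne, so that the aryne is consumed by chloride, by residual isopropylmagnesium chloride or by oligomerisation. Alternatively, the hindered di-ortho-alkoxy arylmagnesium may deprotonate the flavanone at C3 instead of adding, with ring opening of the enolate and loss of configuration at C2. The fallback uses known chemistry only: the pyran ring is closed at C2 by two Mitsunobu inversions and the iodide is kept as the handle for the interflavan bond. It sets out from 12. Mitsunobu esterification with 4-nitrobenzoic acid (PPh3, DIAD, THF) inverts the carbinol carbon and gives (1S,2R)-2-(benzyloxy)-1-[4-(benzyloxy)phenyl]-3-[4,6-bis(benzyloxy)-2-{[(4-chlorophenyl)sulfonyl]oxy}-3-iodophenyl]propyl 4-nitrobenzoate F1. KOH in MeOH/THF then cleaves the benzoate and the aryl sulfonate together to the erythro iodophenol 3,5-bis(benzyloxy)-2-[(2R,3S)-2-(benzyloxy)-3-[4-(benzyloxy)phenyl]-3-hydroxypropyl]-6-iodophenol F2. Intramolecular Mitsunobu etherification (PPh3, DIAD, THF) closes O1–C2 with a second inversion to (2R,3R)-3,5,7-tris(benzyloxy)-2-[4-(benzyloxy)phenyl]-8-iodochromane F3. Iodine–magnesium exchange (iPrMgCl·LiCl, THF, −40 °C) followed by LaCl3·2LiCl and 16 should then give 20, where the route is rejoined.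

Step 12. Hydride delivery to a cation flanked by a twisted, di-ortho-substituted aryl group may show poor facial selectivity, and the acid may ionise the benzylic C2–O bonds or reverse the new interflavan bond. The fallback sets out from 20. Dehydration with catalytic pyridinium p-toluenesulfonate in toluene at 50 °C gives (2S)-7-(benzyloxy)-2-[4-(benzyloxy)phenyl]-4-[(2R,3R)-3,5,7-tris(benzyloxy)-2-[4-(benzyloxy)phenyl]chroman-8-yl]-2H-chromene F4. Hydrogenation over Pd(OH)2/C (H2, THF/MeOH) should add hydrogen to C3=C4 from the face opposite the C2 aryl group (2,4-cis) and cleave the six benzyl ethers in the same operation, arriving directly at 23.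

Step 8. THF from the Grignard solution may erode chelation control and raise the share of the erythro epimer, and iodine–magnesium exchange at the sulfonate-activated aryl iodide may compete with carbonyl addition. The fallback replaces substrate control by catalyst control and sets out from 12 obtained as a mixture of carbinol epimers. Dess–Martin oxidation gives the aryl ketone 3,5-bis(benzyloxy)-2-[(2R)-2-(benzyloxy)-3-[4-(benzyloxy)phenyl]-3-oxopropyl]-6-iodophenyl 4-chlorobenzenesulfonate F5. Corey–Bakshi–Shibata reduction ((R)-2-methyl-CBS-oxazaborolidine, BH3·SMe2, THF, −20 °C), with the aryl group acting as the large substituent, should return the (3R) carbinol 12.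

**Further compounds**
F1 | step 11 | (1S,2R)-2-(benzyloxy)-1-[4-(benzyloxy)phenyl]-3-[4,6-bis(benzyloxy)-2-{[(4-chlorophenyl)sulfonyl]oxy}-3-iodophenyl]propyl 4-nitrobenzoate | O=C(O[C@@H](c1ccc(OCc2ccccc2)cc1)[C@H](OCc1ccccc1)Cc1c(OS(=O)(=O)c2ccc(Cl)cc2)c(I)c(OCc2ccccc2)cc1OCc1ccccc1)c1ccc([N+](=O)[O-])cc1
F2 | step 11 | 3,5-bis(benzyloxy)-2-[(2R,3S)-2-(benzyloxy)-3-[4-(benzyloxy)phenyl]-3-hydroxypropyl]-6-iodophenol | O[C@@H](c1ccc(OCc2ccccc2)cc1)[C@H](OCc1ccccc1)Cc1c(O)c(I)c(OCc2ccccc2)cc1OCc1ccccc1
F3 | step 11 | (2R,3R)-3,5,7-tris(benzyloxy)-2-[4-(benzyloxy)phenyl]-8-iodochromane | Ic1c(OCc2ccccc2)cc(OCc2ccccc2)c2c1O[C@H](c1ccc(OCc3ccccc3)cc1)[C@H](OCc1ccccc1)C2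
F4 | step 12 | (2S)-7-(benzyloxy)-2-[4-(benzyloxy)phenyl]-4-[(2R,3R)-3,5,7-tris(benzyloxy)-2-[4-(benzyloxy)phenyl]chroman-8-yl]-2H-chromene | C1(c2c(OCc3ccccc3)cc(OCc3ccccc3)c3c2O[C@H](c2ccc(OCc4ccccc4)cc2)[C@H](OCc2ccccc2)C3)=C[C@@H](c2ccc(OCc3ccccc3)cc2)Oc2cc(OCc3ccccc3)ccc12
F5 | step 8 | 3,5-bis(benzyloxy)-2-[(2R)-2-(benzyloxy)-3-[4-(benzyloxy)phenyl]-3-oxopropyl]-6-iodophenyl 4-chlorobenzenesulfonate | O=C(c1ccc(OCc2ccccc2)cc1)[C@H](OCc1ccccc1)Cc1c(OS(=O)(=O)c2ccc(Cl)cc2)c(I)c(OCc2ccccc2)cc1OCc1ccccc1
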